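## The problem

Ainsliadimer A is two guaianolide units joined through a central cyclopentane, C3–C4–C15–C15′–C4′ (natural-product numbering; unprimed = diol half, primed = keto half). Each unit is a cis-fused hydroazulene with a trans-fused α-methylene-γ-lactone and a C10 exocyclic methylene. The core carries three contiguous fully substituted stereocentres: the cis tertiary carbinols C3 and C4 and the spiro all-carbon centre C4′, with O3, O4 and C3′ on one face and C2, C5 and C5′ on the other. These three must be set first and in absolute terms, because the eight outer centres can then be relayed from them: C5 and C5′ from the core, C6, C7 and C1 (and their primed partners) from C5 and C5′. The late groups are fragile. C3–OH with C3′=O is a tertiary aldol that base can cleave, the α-methylene lactones are Michael acceptors, and the 1,1-disubstituted C10 alkenes can migrate in acid, so all of them should appear at the end. The enabling feature is that C1 and C5 are bridged by the three core-bound atoms C2–C3–C4, and C1′ and C5′ by C2′–C3′–C4′. An alkyne on each bridge and a vinylcyclopropane on C4 and on C4′ therefore map onto both hydroazulenes at once. One hidden difficulty follows: the alkyne on C3 is vicinal to both vinylcyclopropane-bearing carbons, so its pairing has to be steered.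

## Retrosynthesis

**33 ⇒ 32 ⇒ 31.** No skeletal bond is cut. The C3′ ketone is traced to the silyl-protected carbinol and the diol to its acetonide, so the retro-aldol-prone array is unveiled only in the last two steps. The forward steps need only a fluoride/acid deprotection and oxidation of the single secondary alcohol of 32.

**31 ⇒ 28 ⇒ 27 ⇒ 24.** The two C11=C13 bonds are cut (enolate methylenation). Both C10 methylenes and H1/H1′ are traced to allylsilanes, and both lactone C6–O bonds to hydroboration of C6=C7 alkenes that carry acetic esters on C7. This leaves bis(hydroazulene) 24, whose only centres beyond the core are C5 and C5′. Hydroboration should occur anti to the core (H5 face) and protonation on the convex face, so these steps are relay, not new control. Protodesilylation must precede the methylenation, because an iminium salt would attack the allylsilane.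

**24 ⇒ 23 (key cut).** C1–C5, C9–C10, C1′–C5′ and C9′–C10′ are cut together. Against building each seven-membered ring separately, this removes four rings and leaves a monocyclic core with three stereocentres. C3′ is carried as a silyl ether, not a ketone: a β,γ-alkynyl ketone would drift to the allenone, and borane would reduce the ketone later anyway. The forward step must pair each alkyne with the right vinylcyclopropane and set C5 and C5′ from the core.

**23 ⇒ 21 ⇒ 16 + 19.** Both C7–C11 bonds are cut by a Johnson–Claisen transform and both C5–C6 bonds by addition of a cyclopropylidenemethyl nucleophile to a dialdehyde. Compared with an alkenylmetal already bearing the ester (it would cyclize onto itself) or a hindered Julia olefination, the rearrangement delivers the E-alkene, the cyclopropane and the acetic ester in one strain-releasing step, twice.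

**16 ⇒ 15 ⇒ 14 ⇒ 13 ⇒ 11.** The C10–C14 bonds are cut (acetylide alkylation with a silylmethyl electrophile) and C3′–C2′ (propargyl addition to an aldehyde). C5 and C5′ are held as pivalate and tert-butyl ester until one hydride step frees both; neither has an α-hydrogen, so the acetylide chemistry is safe.

**11 ⇒ 10 ⇒ 9 ⇒ 8 ⇒ 7 ⇒ 5.** The C4–O and C5–O bonds are cut back to an exocyclic C4=C5 alkene. A cis-diol by nucleophilic addition to an α-hydroxy ketone would need attack syn to the neighbouring carbon substituent. Dihydroxylation directed by the C3 hydroxyl puts O4 on the face of O3 by design.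

**5 ⇒ 4 ⇒ 3 ⇒ 2 ⇒ 1.** C3–C2 is cut (propargylzinc addition to the ketone, face set by C4′), then C4=C5 (methylenation), then C4′–C3′ (catalytic asymmetric hydroxymethylation of the commercial β-keto ester 1). One enantioselective step fixes C4′, and C3 and C4 follow by substrate control.

## Roads not taken

**Alternative 1:** The cut is C3–C4′, with O3 and O4 added afterwards. Forward, the C3′ ketone enolate of the C15–C15′-linked bis-guaianolide enol triflate A2 is coupled with its own C3 triflate by zerovalent palladium (Pd2(dba)3, bulky phosphine). This closes the central ring and the spiro centre to give the C3=C4 alkene A1, which is then dihydroxylated from the α face.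
- Merits: both halves arrive complete, and the key step forms the hardest carbon centre late and intramolecularly.
- Weak points: the enolate must form beside two α-methylene lactones. Reductive elimination has to create a quaternary centre at a hindered tertiary carbon. The dihydroxylation must pick the tetrasubstituted C3=C4 alkene over four 1,1-disubstituted alkenes, which is against the normal order of reactivity.
- Comparison: if the halves came from an available guaianolide this road would be clearly shorter. The chosen plan sets against that a core whose three centres are fixed early, each by a named interaction, and no late oxidation in the presence of five alkenes.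

**Alternative 2:** The cuts are C4–C5 and C4′–C5′. Forward, the enamine A5 of cyclopentanone adds twice to the cycloheptenone lactone A4 to give the 2,5-bis adduct A3. The five-membered rings are then closed by C-acylation at C4′ and aldol addition to C3.
- Merits: three simple components, the same building block used twice, and more bonds per step than the chosen plan.
- Weak points: the two intermolecular Michael additions create C4, C5, C4′ and C5′ (and C1, C1′ on protonation) with no element that fixes their relative configuration. The two identical arms of A3 must later behave differently. C4 still needs a face-selective hydroxylation and both C10 ketones a methylenation.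
- Comparison: this road is more convergent on paper. The chosen plan pays with a longer linear sequence but forms C5 and C5′ intramolecularly from a core of defined configuration.

**Alternative 3:** The cut is C15–C15′, with C4–C4′ as a temporary bond. Forward, irradiation near 350 nm dimerizes the exocyclic enone alkenes of two molecules of dehydrozaluzanin C, A7, head to head to the dispiro cyclobutane A6. Cleaving the C4–C4′ bond then releases two enolates, one for the aldol to C3 and one for hydroxylation at C4.
- Merits: every outer stereocentre is already in A7, no protecting groups are needed, and the step count is by far the lowest.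
- Weak points: head-to-head against head-to-tail and the facial sense of the [2+2] are not controlled by anything in A7. The α-methylene lactones are photoactive too. The cyclobutane must open only at C4–C4′, and C4 must be oxygenated on one face in a polyene.
- Comparison: with A7 in hand this is the shortest road. The chosen plan sets against that independence from a natural monomer, access to either enantiomer and to core analogues, and core stereochemistry that rests on ground-state selectivity rules.

Key step: step 19

## Route

Remarks on the chemistry: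
- Carbons keep the natural-product numbering throughout; in the monocyclic intermediates the ring is C3, C4, C15, C15′, C4′.
- The C3′ carbinol (compounds 12–32) ends as the ketone and is carried as a mixture of epimers; its SMILES carry no descriptor there. The same holds for the C5/C5′ carbinols of 21.
- (Bromomethylene)cyclopropane 19 is prepared, not bought.

Step 1
Reactants: 1 tert-butyl 2-oxocyclopentane-1-carboxylate
Product: 2 (S)-hydroxymethyl keto ester
Conditions: 37% aq. HCHO, [Pd((S)-BINAP)(H2O)2](OTf)2 (5 mol %; ligand antipode chosen for the S product), THF, −20 °C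
Reagents that add atoms: formaldehyde, C=O
Why: Catalytic enantioselective aldol reaction with formaldehyde (hydroxymethylation) of a cyclic β-keto ester through a chiral enolate of divalent palladium; it sets C4′, the only centre made by reagent control, and brings in C3′.

Step 2
Reactants: 2 (S)-hydroxymethyl keto ester
Product: 3 silyl ether
Conditions: t-BuPh2SiCl, imidazole, DMF, 0 °C → rt
Reagents that add atoms: tert-butyl(chloro)diphenylsilane, CC(C)(C)[Si](Cl)(c1ccccc1)c1ccccc1
Why: Standard silylation of a primary alcohol; it blocks retro-aldol loss of formaldehyde and makes the C3′ arm the bulky group on the upper face for step 4.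

Step 3
Reactants: 3 silyl ether
Product: 4 α′-methylene ketone
Conditions: (CH2O)n, i-Pr2NH2+ CF3CO2−, THF, reflux; used at once
Reagents that add atoms: formaldehyde (as paraformaldehyde), C=O
Why: Direct Mannich-type α-methylenation of a ketone; only C4 can enolize because C4′ is quaternary, so C5 enters at the right carbon.

Step 4
Reactants: 4 α′-methylene ketone
Product: 5 homopropargylic tertiary alcohol
Conditions: Zn, propargyl bromide, THF, 0 °C → rt; aq. NH4Cl
Reagents that add atoms: propargyl bromide, C#CCBr
Why: Barbier propargylation (allenylzinc, 1,2-addition by the six-membered transition state); zinc chelated between the ketone and ester oxygens holds the ester near the carbonyl plane and leaves the silyloxymethyl group over the upper face, so C2 should enter from the lower face and O3 ends cis to C3′.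

Step 5
Reactants: 5 homopropargylic tertiary alcohol
Product: 7 triol, via osmate ester 6 (not isolated)
Conditions: OsO4 (1.05 equiv), Me2NCH2CH2NMe2, CH2Cl2, −78 °C; then aq. NaHSO3, THF, rt
Reagents that add atoms: osmium tetroxide, O=[Os](=O)(=O)=O
Why: Hydrogen-bond-directed dihydroxylation of an allylic alcohol with the OsO4–diamine complex; delivery syn to the C3 hydroxyl, which is also the less hindered side next to C3, should place O4 cis to O3 and C5 on the lower face.

Step 6
Reactants: 7 triol
Product: 8 pivalate diol
Conditions: t-BuCOCl, pyridine, CH2Cl2, 0 °C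
Reagents that add atoms: pivaloyl chloride, CC(C)(C)C(=O)Cl
Why: Selective acylation of the only primary hydroxyl (C5–OH) beside two tertiary ones; the pivalate has no α-hydrogen and falls in the same hydride step as the C5′ ester.

Step 7
Reactants: 8 pivalate diol
Product: 9 acetonide
Conditions: 2-methoxypropene, PPTS (cat.), CH2Cl2, 0 °C → rt
Reagents that add atoms: 2-methoxypropene, C=C(C)OC
Why: Ketalization of a cis-1,2-diol on a cyclopentane; it protects the β-hydroxy ester at C3 against retro-aldol cleavage and later steers the cycloaddition.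

Step 8
Reactants: 9 acetonide
Product: 10 primary alcohol
Conditions: Bu4NF, AcOH, THF, rt → 40 °C
Reagents that add atoms: none
Why: Fluoride cleavage of the silyl ether; the pivalate, tert-butyl ester, ketal and terminal alkyne are inert, and no enolizable position lies β to an oxygen.

Step 9
Reactants: 10 primary alcohol
Product: 11 aldehyde
Conditions: Dess–Martin periodinane, NaHCO3, CH2Cl2, 0 °C → rt
Reagents that add atoms: none
Why: Dess–Martin oxidation of a neopentyl primary alcohol to a non-enolizable aldehyde (C3′).

Step 10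
Reactants: 11 aldehyde
Product: 12 homopropargylic secondary alcohol
Conditions: Zn, propargyl bromide, THF, 0 °C; aq. NH4Cl
Reagents that add atoms: propargyl bromide, C#CCBr
Why: Barbier propargylation of an aldehyde forms C3′–C2′ and brings in C1′ and C10′; the new carbinol centre is not controlled and need not be, since it becomes the ketone.

Step 11
Reactants: 12 homopropargylic secondary alcohol
Product: 13 silyl ether diyne
Conditions: t-BuMe2SiOTf, 2,6-lutidine, CH2Cl2, −78 → 0 °C
Reagents that add atoms: tert-butyldimethylsilyl triflate, CC(C)(C)[Si](C)(C)OS(=O)(=O)C(F)(F)F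
Why: Silylation of a hindered secondary alcohol with the silyl triflate; the ether must last until step 23.

Step 12
Reactants: 13 silyl ether diyne
Product: 14 bis(propargylsilane)
Conditions: LiN(i-Pr)2 (2.3 equiv), THF, −78 °C; Me3SiCH2OTf (2.6 equiv), −78 → 0 °C
Reagents that add atoms: (trimethylsilyl)methyl triflate, C[Si](C)(C)COS(=O)(=O)C(F)(F)F
Why: Twofold C-alkylation of lithium acetylides with an α-silyl electrophile (known route to propargylsilanes); neither ester has an α-hydrogen, and the amide base does not add to them.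

Step 13
Reactants: 14 bis(propargylsilane)
Product: 15 diol
Conditions: LiAlH4, THF, 0 °C → rt
Reagents that add atoms: none
Why: Hydride reduction of the tert-butyl ester (C5′) and cleavage of the pivalate (C5) in one step; silyl ether, ketal and propargylsilanes are inert.

Step 14
Reactants: 15 diol
Product: 16 dialdehyde
Conditions: (COCl)2, DMSO, CH2Cl2, −78 °C; Et3N, −78 → 0 °C; used at once
Reagents that add atoms: none
Why: Swern oxidation; both hydroxyls are activated before the base is added, which avoids the lactol and lactone that a stepwise oxidant would give from a cis-1,3-bis(hydroxymethyl) array.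

Step 15
Reactants: 17 methylenecyclopropane
Product: 18 1-bromo-1-(bromomethyl)cyclopropane
Conditions: Br2, CH2Cl2, −40 °C
Reagents that add atoms: bromine, BrBr
Why: Electrophilic bromine addition to the exocyclic alkene at low temperature, where the cyclopropane survives.

Step 16
Reactants: 18 1-bromo-1-(bromomethyl)cyclopropane
Product: 19 (bromomethylene)cyclopropane
Conditions: KOt-Bu, DMSO, 15 °C
Reagents that add atoms: none
Why: E2 dehydrobromination; loss of a ring hydrogen would give a cyclopropene, so the exocyclic vinyl bromide should form.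

Step 17
Reactants: 16 dialdehyde; 19 (bromomethylene)cyclopropane
Product: 21 bis(allylic alcohol), via (cyclopropylidenemethyl)lithium 20 (not isolated)
Conditions: 19 (5 equiv), t-BuLi (10 equiv), Et2O, −78 °C; then 16 in THF, −78 → 0 °C; aq. NH4Cl
Reagents that add atoms: none
Why: Lithium–bromine exchange and 1,2-addition of the vinyllithium to two non-enolizable aldehydes form C5–C6 and C5′–C6′; excess reagent and warming reopen the lactolate that the first alkoxide can form with the second aldehyde, and the carbinol configurations are lost in step 18.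

Step 18
Reactants: 21 bis(allylic alcohol)
Product: 23 bis-alkyne bis(vinylcyclopropane), via bis(ketene acetal) 22 (not isolated)
Conditions: MeC(OMe)3 (excess), EtCO2H (5 mol %), xylene, 135 °C, MeOH distilled off
Reagents that add atoms: trimethyl orthoacetate, CC(OC)(OC)OC
Why: Twofold Johnson–Claisen rearrangement onto the alkylidenecyclopropane terminus forms C7–C11 and C7′–C11′; the chair transition state with the core pseudo-equatorial should give the E alkenes, and relief of alkylidenecyclopropane strain drives it.

Step 19
Reactants: 23 bis-alkyne bis(vinylcyclopropane)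
Product: 24 bis(hydroazulene)
Conditions: [Rh(CO)2Cl]2 (5 mol %), ClCH2CH2Cl, 80 °C, 0.01 M
Reagents that add atoms: none
Why: Monovalent rhodium binds each vinylcyclopropane, opens the strained ring to a rhodacyclohexene (trivalent rhodium), inserts the tethered alkyne at the allyl terminus (C1–C5, C1′–C5′) and reductively eliminates (C9–C10, C9′–C10′). The closest known reaction is the rhodium-catalysed intramolecular [5+2] cycloaddition of alkyne-tethered vinylcyclopropanes with a three-atom tether, here run twice in one molecule. Rings A5 and B5 close by alkyne insertion through the tethers C2–C3–C4 and C2′–C3′–C4′ (five-membered closure onto the alkene carbon); rings A7 and B7 close in the ring-expanding reductive elimination. C5: the ketal methyl group that points into the cleft between the dioxolane and the new ring should push C6 to the side of C15, so H5 ends syn to O4. C5′: C6′ should avoid the fully substituted C3 and turn to C15′H2, so H5′ ends syn to C3. The step also needs the alkyne on C3 to pair with the vinylcyclopropane on C4 and not with that on C4′; the ketal holds the C3–C2 and C4–C5 bonds eclipsed, the alkene on C4′ is the more hindered one, and closure of ring B removes the competing partner. The 1-substituted cyclopropanes speed the ring opening and place the acetic esters on C7 and C7′, and the silylmethyl groups end on C10 and C10′.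

Step 20
Reactants: 24 bis(hydroazulene)
Product: 27 bis-lactone bis(allylsilane), via bis(alkylborane) 25 (not isolated), via diol diester 26 (not isolated)
Conditions: BH3·THF (2.5 equiv), THF, 0 °C; 30% H2O2, aq. NaOAc, 0 °C → rt; then PPTS, toluene, 80 °C
Reagents that add atoms: hydrogen peroxide, OO
Why: Hydroboration–oxidation of the two trisubstituted alkenes (the tetrasubstituted allylsilane alkenes react far more slowly); syn addition on the H5/H5′ face, away from the core, should give C6–OH and H7 on that face, hence trans hydroxy esters that lactonize to the trans-fused γ-lactones.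

Step 21
Reactants: 27 bis-lactone bis(allylsilane)
Product: 28 bis(exocyclic methylene) bis-lactone
Conditions: CF3CO2H (5 equiv), CH2Cl2, −20 °C, short contact; NaHCO3 quench
Reagents that add atoms: none
Why: Protodesilylation of allylsilanes with allylic transposition: protonation at C1 and C1′ on the convex face (that of H5 and H5′) should give the cis ring fusions, and loss of silicon gives the C10 and C10′ methylenes.

Step 22
Reactants: 28 bis(exocyclic methylene) bis-lactone
Product: 31 bis(α-methylene lactone), via bis(Mannich base) 29 (not isolated), via bis(ammonium iodide) 30 (not isolated)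
Conditions: LiN(SiMe3)2 (2.5 equiv), THF, −78 °C; CH2=NMe2+ I− (3 equiv), −78 °C → rt; then MeI, CH2Cl2; aq. NaHCO3
Reagents that add atoms: N,N-dimethylmethyleneiminium iodide (Eschenmoser's salt), C=[N+](C)C.[I-]
Why: Lactone enolate aminomethylation, quaternization and elimination (Eschenmoser methylenation); it follows step 21 because the iminium salt would otherwise attack the allylsilanes.

Step 23
Reactants: 31 bis(α-methylene lactone)
Product: 32 triol
Conditions: 48% aq. HF, MeCN, 0 °C → rt
Reagents that add atoms: none
Why: Aqueous HF in acetonitrile cleaves the secondary silyl ether and hydrolyses the ketal while sparing the alkenes and lactones; no ketone is present yet, so no aldol array sees acid.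

Step 24
Reactants: 32 triol
Product: 33 ainsliadimer A
Conditions: Dess–Martin periodinane, NaHCO3, CH2Cl2, 0 °C
Reagents that add atoms: none
Why: Dess–Martin oxidation of the only secondary alcohol (C3′, either epimer); the two tertiary hydroxyls cannot be oxidized and the buffered, base-free medium spares the new β-hydroxy ketone.

## Compound list

1 | tert-butyl 2-oxocyclopentane-1-carboxylate | O=C1CCCC1C(=O)OC(C)(C)C | starting material
2 | tert-butyl (1S)-1-(hydroxymethyl)-2-oxocyclopentane-1-carboxylate (ring = C4′, C3, C4, C15, C15′; CH2OH = C3′; ester carbon = C5′) | O=C1CCC[C@@]1(CO)C(=O)OC(C)(C)C | intermediate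
3 | tert-butyl (1S)-1-{[(tert-butyldiphenylsilyl)oxy]methyl}-2-oxocyclopentane-1-carboxylate | O=C1CCC[C@@]1(CO[Si](c1ccccc1)(c1ccccc1)C(C)(C)C)C(=O)OC(C)(C)C | intermediate
4 | tert-butyl (1S)-1-{[(tert-butyldiphenylsilyl)oxy]methyl}-3-methylidene-2-oxocyclopentane-1-carboxylate | O=C1C(=C)CC[C@@]1(CO[Si](c1ccccc1)(c1ccccc1)C(C)(C)C)C(=O)OC(C)(C)C | intermediate
5 | tert-butyl (1S,2R)-1-{[(tert-butyldiphenylsilyl)oxy]methyl}-2-hydroxy-3-methylidene-2-(prop-2-yn-1-yl)cyclopentane-1-carboxylate (C3–OH cis to the silyloxymethyl group) | C#CC[C@@]1(O)C(=C)CC[C@]1(C(=O)OC(C)(C)C)CO[Si](c1ccccc1)(c1ccccc1)C(C)(C)C | intermediate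
6 | cyclic osmate ester of 5 across O4 and O5 with chelating tetramethylethylenediamine (hexavalent osmium) | C#CC[C@@]1(O)[C@@]2(CO[Os-2]3(=O)(=O)(O2)[N+](C)(C)CC[N+]3(C)C)CC[C@]1(C(=O)OC(C)(C)C)CO[Si](c1ccccc1)(c1ccccc1)C(C)(C)C | intermediate
7 | triol: cyclopentane with C3–OH and C4–OH cis to each other and to the C4′ silyloxymethyl group; propargyl on C3, CH2OH (C5) on C4 and tert-butyl ester on C4′ on the other face | C#CC[C@@]1(O)[C@@](O)(CO)CC[C@]1(C(=O)OC(C)(C)C)CO[Si](c1ccccc1)(c1ccccc1)C(C)(C)C | intermediate
8 | C5 pivalate of 7 | C#CC[C@@]1(O)[C@@](O)(COC(=O)C(C)(C)C)CC[C@]1(C(=O)OC(C)(C)C)CO[Si](c1ccccc1)(c1ccccc1)C(C)(C)C | intermediate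
9 | C3,C4-O-isopropylidene ketal of 8 | C#CC[C@@]12OC(C)(C)O[C@]1(COC(=O)C(C)(C)C)CC[C@]2(C(=O)OC(C)(C)C)CO[Si](c1ccccc1)(c1ccccc1)C(C)(C)C | intermediate
10 | C3′ primary alcohol (9 without the silyl group) | C#CC[C@@]12OC(C)(C)O[C@]1(COC(=O)C(C)(C)C)CC[C@]2(C(=O)OC(C)(C)C)CO | intermediate
11 | C3′ aldehyde | C#CC[C@@]12OC(C)(C)O[C@]1(COC(=O)C(C)(C)C)CC[C@]2(C(=O)OC(C)(C)C)C=O | intermediate
12 | C3′ homopropargylic alcohol (both C3′ epimers) | C#CC[C@@]12OC(C)(C)O[C@]1(COC(=O)C(C)(C)C)CC[C@]2(C(=O)OC(C)(C)C)C(O)CC#C | intermediate
13 | C3′ tert-butyldimethylsilyl ether of 12 with two terminal alkynes | C#CC[C@@]12OC(C)(C)O[C@]1(COC(=O)C(C)(C)C)CC[C@]2(C(=O)OC(C)(C)C)C(O[Si](C)(C)C(C)(C)C)CC#C | intermediate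
14 | bis(propargylsilane): both alkynes capped with CH2SiMe3 (C14, C14′) | C[Si](C)(C)CC#CC[C@@]12OC(C)(C)O[C@]1(COC(=O)C(C)(C)C)CC[C@]2(C(=O)OC(C)(C)C)C(O[Si](C)(C)C(C)(C)C)CC#CC[Si](C)(C)C | intermediate
15 | C5,C5′ diol (cis-1,3-bis(hydroxymethyl) on C4 and C4′) | C[Si](C)(C)CC#CC[C@@]12OC(C)(C)O[C@]1(CO)CC[C@]2(CO)C(O[Si](C)(C)C(C)(C)C)CC#CC[Si](C)(C)C | intermediate
16 | C5,C5′ dialdehyde | C[Si](C)(C)CC#CC[C@@]12OC(C)(C)O[C@]1(C=O)CC[C@]2(C=O)C(O[Si](C)(C)C(C)(C)C)CC#CC[Si](C)(C)C | intermediate
17 | methylenecyclopropane | C=C1CC1 | starting material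
18 | 1-bromo-1-(bromomethyl)cyclopropane | BrCC1(Br)CC1 | intermediate
19 | (bromomethylene)cyclopropane | BrC=C1CC1 | intermediate
20 | (cyclopropylidenemethyl)lithium | [Li]C=C1CC1 | intermediate
21 | bis(allylic alcohol): C5 and C5′ each CH(OH)–CH=cyclopropylidene (carbinol epimers) | C[Si](C)(C)CC#CC[C@@]12OC(C)(C)O[C@]1(C(O)C=C1CC1)CC[C@]2(C(O)C=C1CC1)C(O[Si](C)(C)C(C)(C)C)CC#CC[Si](C)(C)C | intermediate
22 | bis(ketene O-methyl acetal) of 21 | C[Si](C)(C)CC#CC[C@@]12OC(C)(C)O[C@]1(C(OC(=C)OC)C=C1CC1)CC[C@]2(C(OC(=C)OC)C=C1CC1)C(O[Si](C)(C)C(C)(C)C)CC#CC[Si](C)(C)C | intermediate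
23 | key precursor: central cyclopentane acetonide with silylmethyl alkyne arms on C3 and (via C3′–OSiMe2t-Bu) on C4′, and (E)-2-[1-(2-methoxy-2-oxoethyl)cyclopropyl]ethenyl arms on C4 and C4′ | C[Si](C)(C)CC#CC[C@@]12OC(C)(C)O[C@]1(/C=C/C1(CC(=O)OC)CC1)CC[C@]2(/C=C/C1(CC(=O)OC)CC1)C(O[Si](C)(C)C(C)(C)C)CC#CC[Si](C)(C)C | intermediate
24 | bis(bicyclo[5.3.0]decadiene): C1=C10 allylsilane and C6=C7 acetic ester in each half; H5 syn to O4, H5′ syn to C3; C3′–OSiMe2t-Bu | C[Si](C)(C)CC1=C2C[C@]43OC(C)(C)O[C@]3([C@@H]2C=C(CC(=O)OC)CC1)CC[C@]45C(O[Si](C)(C)C(C)(C)C)CC6=C(C[Si](C)(C)C)CCC(CC(=O)OC)=C[C@H]65 | intermediate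
25 | bis(alkylborane): BH2 on C6 and C6′, H on C7 and C7′, all on the H5/H5′ face | C[Si](C)(C)CC1=C2C[C@]43OC(C)(C)O[C@]3([C@@H]2[C@@H](B)[C@H](CC(=O)OC)CC1)CC[C@]45C(O[Si](C)(C)C(C)(C)C)CC6=C(C[Si](C)(C)C)CC[C@@H](CC(=O)OC)[C@H](B)[C@H]65 | intermediate
26 | diol diester: C6–OH and C6′–OH trans to the C7 and C7′ acetic esters | C[Si](C)(C)CC1=C2C[C@]43OC(C)(C)O[C@]3([C@@H]2[C@@H](O)[C@H](CC(=O)OC)CC1)CC[C@]45C(O[Si](C)(C)C(C)(C)C)CC6=C(C[Si](C)(C)C)CC[C@@H](CC(=O)OC)[C@H](O)[C@H]65 | intermediate
27 | bis(trans-fused γ-lactone) with both tetrasubstituted allylsilanes intact | C[Si](C)(C)CC1=C2C[C@]43OC(C)(C)O[C@]3([C@@H]2[C@H]7OC(=O)C[C@@H]7CC1)CC[C@]45C(O[Si](C)(C)C(C)(C)C)CC6=C(C[Si](C)(C)C)CC[C@H]7CC(=O)O[C@@H]7[C@H]65 | intermediate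
28 | bis-lactone with C10 and C10′ exocyclic methylenes and cis ring fusions (H1 syn to H5, H1′ syn to H5′) | C=C1[C@@H]2C[C@]43OC(C)(C)O[C@]3([C@@H]2[C@H]7OC(=O)C[C@@H]7CC1)CC[C@]45C(O[Si](C)(C)C(C)(C)C)C[C@H]6C(=C)CC[C@H]7CC(=O)O[C@@H]7[C@H]65 | intermediate
29 | bis(Mannich base): CH2NMe2 on C11 and C11′ | C=C1[C@@H]2C[C@]43OC(C)(C)O[C@]3([C@@H]2[C@H]7OC(=O)C(CN(C)C)[C@@H]7CC1)CC[C@]45C(O[Si](C)(C)C(C)(C)C)C[C@H]6C(=C)CC[C@H]7C(CN(C)C)C(=O)O[C@@H]7[C@H]65 | intermediate
30 | bis(trimethylammoniomethyl) lactone diiodide | C=C1[C@@H]2C[C@]43OC(C)(C)O[C@]3([C@@H]2[C@H]7OC(=O)C(C[N+](C)(C)C)[C@@H]7CC1)CC[C@]45C(O[Si](C)(C)C(C)(C)C)C[C@H]6C(=C)CC[C@H]7C(C[N+](C)(C)C)C(=O)O[C@@H]7[C@H]65.[I-].[I-] | intermediate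
31 | bis(α-methylene lactone): ainsliadimer A skeleton with C3,C4 acetonide and C3′–OSiMe2t-Bu | C=C1[C@@H]2C[C@]43OC(C)(C)O[C@]3([C@@H]2[C@H]7OC(=O)C(=C)[C@@H]7CC1)CC[C@]45C(O[Si](C)(C)C(C)(C)C)C[C@H]6C(=C)CC[C@H]7C(=C)C(=O)O[C@@H]7[C@H]65 | intermediate
32 | 3′-deoxo-3′-hydroxyainsliadimer A (triol, C3′ epimers) | C=C1[C@@H]2C[C@@]4(O)[C@@](O)([C@@H]2[C@H]7OC(=O)C(=C)[C@@H]7CC1)CC[C@]45C(O)C[C@H]6C(=C)CC[C@H]7C(=C)C(=O)O[C@@H]7[C@H]65 | intermediate
33 | ainsliadimer A | C=C1C(=O)O[C@@H]2[C@@H]3[C@@H](C[C@@]4(O)[C@]3(O)CC[C@]43C(=O)C[C@H]4C(=C)CC[C@H]5C(=C)C(=O)O[C@@H]5[C@H]43)C(=C)CC[C@@H]12 | target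

## Step count and risks

Total: 24 steps. Longest linear sequence: 22 steps (1 → 33, steps 1–14 and 17–24); the two-step preparation of 19 is the only branch.

**Step 19 (key step).** Most likely failure: mis-pairing. The alkyne on C3 sits three atoms from the alkene carbon of both vinylcyclopropanes and may engage the one on C4′ before ring B has closed; the remaining alkyne and vinylcyclopropane then cannot reach each other. Second, the cleft argument for the C5 face rests on one ketal methyl group.

Fallback: two single cycloadditions with ring A first. It sets out from 14 and returns at 24.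
- i-Bu2AlH at −78 °C should cleave only the pivalate of 14 and give the C5 alcohol F1.
- Swern oxidation gives the C5 aldehyde F2.
- One addition of 20 gives the C5 allylic alcohol F3, with the tert-butyl ester still in place.
- LiAlH4 gives the C5′ primary alcohol F4.
- Johnson–Claisen rearrangement, then K2CO3/MeOH to free the primary hydroxyl, gives the mono(vinylcyclopropane) F5.
- [Rh(CO)2Cl]2 then has only one alkyne–vinylcyclopropane pair within reach and gives the ring-A cycloadduct F6.
- Dess–Martin oxidation gives the C5′ aldehyde F7; 20 adds far faster to the aldehyde than to the methyl ester at −78 °C and gives the C5′ allylic alcohol F8.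
- A second Johnson–Claisen rearrangement gives the ring-A adduct with the C4′ vinylcyclopropane F9, and a second rhodium cycloaddition closes rings B5 and B7 to give 24.

**Step 4.** Most likely failure: poor facial selectivity at C3. The tert-butyl ester and the silyloxymethyl group are both large, and if chelation is weak the propargyl group may enter from both faces.

Fallback: make C3 planar and set C3 and C4 together. It sets out from 5 (any epimer ratio) and returns at 10.
- Re2O7-catalysed 1,3-transposition of the tertiary allylic alcohol gives the tetrasubstituted cyclopentene with a primary allylic alcohol F10.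
- Pivaloylation gives the allylic pivalate F11.
- Bu4NF gives the free C3′ hydroxymethyl compound F12.
- OsO4 with tetramethylethylenediamine, directed by that hydroxyl and opposed by the tert-butyl ester on the other face, gives the triol F13.
- Ketalization with 2-methoxypropene gives 10.

**Step 18.** Most likely failure: acid- and heat-driven loss of the propargylic silyl groups (to allenes) or ionization of the alkylidenecyclopropyl carbinols during the long heating, and slow orthoester exchange at the two neopentyl carbinols.

Fallback: Ireland–Claisen rearrangement, which is basic and runs below 70 °C. It sets out from 21 and returns at 23.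
- Acetylation gives the bis(acetate) F14.
- LiN(i-Pr)2/Me3SiCl at −78 °C, warming to 60 °C and hydrolysis give the bis(acetic acid) F15.
- Me3SiCHN2 gives 23.

**Step 21.** Most likely failure: protonation of C1 or C1′ from the concave face (trans ring fusion), or acid-driven migration of the new exocyclic alkenes into the ring.

Fallback: move the protodesilylation one stage earlier. It sets out from 26, isolated after the oxidative work-up of step 20, and returns at 28.
- The free C6 and C6′ hydroxyls lie on the H5/H5′ face next to C1 and C1′ and can relay the proton from that side under a milder acid (TsOH·H2O, MeCN, 0 °C). This should give the bis(exocyclic methylene) diol diester F16.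
- PPTS in toluene then lactonizes it to 28.

**Step 23.** Most likely failure: incomplete hydrolysis of the ketal, which sits on two fully substituted carbons, or alkene migration if the acid is forced.

Fallback: change the order and cleave the ketal without water. It sets out from 31 and returns at 33.
- HF·pyridine removes only the silyl group and gives the C3′ carbinol ketal F17.
- Dess–Martin oxidation gives the C3′ ketone ketal F18.
- Me2BBr in CH2Cl2 at −78 °C, helped by coordination to the neighbouring carbonyl, opens the ketal, and aqueous work-up gives 33.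

## Further compounds

F1 | step 19 | C5 alcohol with C5′ tert-butyl ester | C[Si](C)(C)CC#CC[C@@]12OC(C)(C)O[C@]1(CO)CC[C@]2(C(=O)OC(C)(C)C)C(O[Si](C)(C)C(C)(C)C)CC#CC[Si](C)(C)C
F2 | step 19 | C5 aldehyde with C5′ tert-butyl ester | C[Si](C)(C)CC#CC[C@@]12OC(C)(C)O[C@]1(C=O)CC[C@]2(C(=O)OC(C)(C)C)C(O[Si](C)(C)C(C)(C)C)CC#CC[Si](C)(C)C
F3 | step 19 | C5 allylic alcohol with C5′ tert-butyl ester | C[Si](C)(C)CC#CC[C@@]12OC(C)(C)O[C@]1(C(O)C=C1CC1)CC[C@]2(C(=O)OC(C)(C)C)C(O[Si](C)(C)C(C)(C)C)CC#CC[Si](C)(C)C
F4 | step 19 | C5 allylic alcohol with C5′ primary alcohol | C[Si](C)(C)CC#CC[C@@]12OC(C)(C)O[C@]1(C(O)C=C1CC1)CC[C@]2(CO)C(O[Si](C)(C)C(C)(C)C)CC#CC[Si](C)(C)C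
F5 | step 19 | mono(vinylcyclopropane) on C4 with C5′ primary alcohol | C[Si](C)(C)CC#CC[C@@]12OC(C)(C)O[C@]1(/C=C/C1(CC(=O)OC)CC1)CC[C@]2(CO)C(O[Si](C)(C)C(C)(C)C)CC#CC[Si](C)(C)C
F6 | step 19 | ring-A cycloadduct with C5′ primary alcohol | C[Si](C)(C)CC1=C2C[C@]43OC(C)(C)O[C@]3([C@@H]2C=C(CC(=O)OC)CC1)CC[C@]4(CO)C(O[Si](C)(C)C(C)(C)C)CC#CC[Si](C)(C)C
F7 | step 19 | ring-A cycloadduct with C5′ aldehyde | C[Si](C)(C)CC1=C2C[C@]43OC(C)(C)O[C@]3([C@@H]2C=C(CC(=O)OC)CC1)CC[C@]4(C=O)C(O[Si](C)(C)C(C)(C)C)CC#CC[Si](C)(C)C
F8 | step 19 | ring-A cycloadduct with C5′ allylic alcohol | C[Si](C)(C)CC1=C2C[C@]43OC(C)(C)O[C@]3([C@@H]2C=C(CC(=O)OC)CC1)CC[C@]4(C(O)C=C5CC5)C(O[Si](C)(C)C(C)(C)C)CC#CC[Si](C)(C)C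
F9 | step 19 | ring-A cycloadduct with the C4′ vinylcyclopropane | C[Si](C)(C)CC1=C2C[C@]43OC(C)(C)O[C@]3([C@@H]2C=C(CC(=O)OC)CC1)CC[C@]4(/C=C/C5(CC(=O)OC)CC5)C(O[Si](C)(C)C(C)(C)C)CC#CC[Si](C)(C)C
F10 | step 4 | tetrasubstituted cyclopentene with primary allylic alcohol | C#CCC1=C(CO)CC[C@]1(C(=O)OC(C)(C)C)CO[Si](c1ccccc1)(c1ccccc1)C(C)(C)C
F11 | step 4 | allylic pivalate | C#CCC1=C(COC(=O)C(C)(C)C)CC[C@]1(C(=O)OC(C)(C)C)CO[Si](c1ccccc1)(c1ccccc1)C(C)(C)C
F12 | step 4 | allylic pivalate with free C3′ hydroxymethyl group | C#CCC1=C(COC(=O)C(C)(C)C)CC[C@]1(C(=O)OC(C)(C)C)CO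
F13 | step 4 | C3,C4,C3′ triol pivalate | C#CC[C@@]1(O)[C@@](O)(COC(=O)C(C)(C)C)CC[C@]1(C(=O)OC(C)(C)C)CO
F14 | step 18 | bis(acetate) of 21 | C[Si](C)(C)CC#CC[C@@]12OC(C)(C)O[C@]1(C(OC(C)=O)C=C1CC1)CC[C@]2(C(OC(C)=O)C=C1CC1)C(O[Si](C)(C)C(C)(C)C)CC#CC[Si](C)(C)C
F15 | step 18 | bis(acetic acid) corresponding to 23 | C[Si](C)(C)CC#CC[C@@]12OC(C)(C)O[C@]1(/C=C/C1(CC(=O)O)CC1)CC[C@]2(/C=C/C1(CC(=O)O)CC1)C(O[Si](C)(C)C(C)(C)C)CC#CC[Si](C)(C)C
F16 | step 21 | bis(exocyclic methylene) diol diester | C=C1[C@@H]2C[C@]43OC(C)(C)O[C@]3([C@@H]2[C@@H](O)[C@H](CC(=O)OC)CC1)CC[C@]45C(O[Si](C)(C)C(C)(C)C)C[C@H]6C(=C)CC[C@@H](CC(=O)OC)[C@H](O)[C@H]65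
F17 | step 23 | C3′ carbinol ketal | C=C1[C@@H]2C[C@]43OC(C)(C)O[C@]3([C@@H]2[C@H]7OC(=O)C(=C)[C@@H]7CC1)CC[C@]45C(O)C[C@H]6C(=C)CC[C@H]7C(=C)C(=O)O[C@@H]7[C@H]65
F18 | step 23 | C3′ ketone ketal (ainsliadimer A acetonide) | C=C1[C@@H]2C[C@]43OC(C)(C)O[C@]3([C@@H]2[C@H]7OC(=O)C(=C)[C@@H]7CC1)CC[C@]45C(=O)C[C@H]6C(=C)CC[C@H]7C(=C)C(=O)O[C@@H]7[C@H]65
A1 | alternative 1 | 3,4-didehydro-3,4-dideoxyainsliadimer A (C3=C4 alkene) | C=C1C(=O)O[C@@H]2[C@@H]3[C@@H](CC4=C3CC[C@]45C(=O)C[C@H]6C(=C)CC[C@H]7C(=C)C(=O)O[C@@H]7[C@H]65)C(=C)CC[C@@H]12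
A2 | alternative 1 | C15–C15′-linked bis-guaianolide with C3 enol triflate and C3′ ketone | C=C1C(=O)O[C@@H]2[C@@H]3[C@@H](CC(OS(=O)(=O)C(F)(F)F)=C3CCC4C(=O)C[C@H]5C(=C)CC[C@H]6C(=C)C(=O)O[C@@H]6[C@H]54)C(=C)CC[C@@H]12
A3 | alternative 2 | 2,5-bis adduct of cyclopentanone | O=C1[C@H](CC[C@@H]1[C@H]2[C@@H](CC(=O)OC)C(=O)CC[C@H]3CC(=O)O[C@H]23)[C@H]2[C@@H](CC(=O)OC)C(=O)CC[C@H]3CC(=O)O[C@H]23
A4 | alternative 2 | cycloheptenone lactone acceptor | O=C1CC[C@H]2CC(=O)O[C@@H]2C=C1CC(=O)OC
A5 | alternative 2 | 1-(cyclopent-1-en-1-yl)pyrrolidine | C1CCN(C1)C1=CCCC1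
A6 | alternative 3 | head-to-head dispiro cyclobutane dimer | C=C1C(=O)O[C@@H]2[C@@H]3[C@@H](CC(=O)[C@]34CC[C@]45C(=O)C[C@H]6C(=C)CC[C@H]7C(=C)C(=O)O[C@@H]7[C@H]65)C(=C)CC[C@@H]12
A7 | alternative 3 | dehydrozaluzanin C | C=C1C(=O)C[C@H]2C(=C)CC[C@H]3C(=C)C(=O)O[C@@H]3[C@@H]12
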